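Time was what I read these runs along, asking how the pace of making product in the flask answers to the free catalyst charged.

| setting | autumn | dawn | flask |
|---|---|---|---|
| starting material | 0.050 M | 0.050 M | 0.050 M |
| reagent | 0.075 M | 0.075 M | 0.0750 M |
| free catalyst | 0.50 mM | 2 mM | 1.0 mM |
| remark | run made earlier | run made earlier |  |

| run | time / h | product / % | starting material / % |
|---|---|---|---|
| autumn | 0.833 | 6.5 | 92.0 |
| autumn | 1.33 | 10.8 | 88.1 |
| autumn | 2.00 | 16.6 | 83.3 |
| autumn | 4.00 | 30.9 | 68.4 |
| autumn | 6.00 | 42.9 | 57.2 |
| autumn | 10.0 | 61.9 | 37.5 |
| dawn | 1.50 | 35.7 | 61.0 |
| dawn | 3.00 | 60.0 | 34.8 |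
| dawn | 5.00 | 81.6 | 16.1 |
| dawn | 6.00 | 87.8 | 9.5 |
| dawn | 8.00 | 93.9 | 3.2 |
| dawn | 10.0 | 96.4 | 1.1 |

(standard deviation of a reading: 0.5 percentage points)

- in percentages every species weighs as the starting material in it: one idle complex or resting dimer counts as two
- steps under discussion: starting material + free catalyst -> catalyst intermediate A; catalyst intermediate A -> catalyst intermediate B; starting material + catalyst intermediate D <-> idle complex; catalyst intermediate D <-> free catalyst + product; reagent + catalyst intermediate B <-> catalyst intermediate C; catalyst intermediate C -> catalyst intermediate D; 2 catalyst intermediate B <-> resting dimer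

* apparent order in free catalyst when 10% of the starting material are converted (percent change of the rate of making product for one percent more free catalyst charged)

In the first instants the catalyst takes up starting material. At 1.50 h in the dawn run, starting material and product together fell short of the charge by a reading of 3.30%, and the catalyst charged there is 4.00% of the starting material. So I read that shortfall as material riding on the catalyst.

Through the middle I counted turnovers, using the pseudo-first-order constant from the earliest reading past 10% conversion in each run:

autumn constant 0.0953 h⁻¹, dawn constant 0.330 h⁻¹

turnovers at 10% conversion: autumn 8.57 h⁻¹, dawn 7.41 h⁻¹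

flask, midway on a log scale: 7.97 h⁻¹

order: 0.895

I carried this turnover rate, the starting material turned per hour by each catalyst charged: an order of one means it stays put as the charge changes.

By the end of the dawn run, at 10.0 h, the average constant had climbed to 0.451 h⁻¹. The constant climbed as the dawn run went on, so my dawn figure, read beyond 10% conversion, leans high.

The forecast gave 0.83, below my 0.895: “Sequestration makes the order sublinear and falling with loading.”

The flask gave 0.86.

    starting material + free catalyst → catalyst intermediate A (k = 1000 M⁻¹ h⁻¹)
    catalyst intermediate A → catalyst intermediate B (k = 54.0 h⁻¹)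
    starting material + catalyst intermediate D ⇌ idle complex, settled at all times (K = 9.10 M⁻¹)
    catalyst intermediate D ⇌ free catalyst + product (K = 0.0220 M, k = 75.0 h⁻¹)
    reagent + catalyst intermediate B ⇌ catalyst intermediate C (K = 1000 M⁻¹, k = 560 M⁻¹ h⁻¹)
    catalyst intermediate C → catalyst intermediate D (k = 62.0 h⁻¹)
    2 catalyst intermediate B ⇌ resting dimer, settled at all times (K = 2200 M⁻¹)

At 10% conversion, reached at 0.559 h, the flask made product at 0.00771 M h⁻¹, a turnover rate in product of 7.71 h⁻¹ against my 7.97 h⁻¹, reckoned on starting material. Part of the reason the turnover rate sinks with charge is the binding of catalyst intermediate B into resting dimer, which holds 17.2% of this flask's catalyst at that moment. This flask run without that binding proves it: the rate there is 1.21 times the actual one, the order is 1.0, and the turnover rate is 9.31 h⁻¹. That binding is also the largest single effect on this flask's order in reagent at that conversion, which is 0.49 with it and 0.25 without it.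

(All runs stem from a simulated flask from invented constants; the scatter is artificial.)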